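**Retrosynthetic overview**

1. The furan ring of the 2-arylbenzofuran is cut at O1'–C2' and C3'–C3a' into iodophenol 19 and aryl alkyne 13 (Sonogashira coupling, then 5-endo-dig closure). The 1,1-dimethylallyl group at C7' comes from an aromatic Claisen shift of a prenyl ether whose other ortho carbon is blocked by iodine.
2. The pyran ring of the chroman (O1, C2, C3, C4, C4a, C8a) is never closed as a six-membered ring. An aryl radical at C4a first closes a five-membered 2,2-dimethyl-2,3-dihydrobenzofuran ring (O1, C2, C3, C4a, C8a) with C4 outside it as CH2•. A 1,2-aryl (neophyl) shift of C4a from C3 to C4 then expands this ring to the pyran.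
3. Enabling feature: C4a lies between the O1-bearing C8a and the carbon-substituted C5, and para to the C7 oxygen. The bridged cyclohexadienyl radical of the shift is therefore stabilised by a para oxygen and an ortho nitrile. C2 is the fully substituted O–CMe2 carbon next to the migrating centre. Both resorcinol oxygens carry the same O–CMe2–CH=CH2 group, and the iodine at C4a decides which becomes O1; the other is removed later by Pd(0) to give the C7 hydroxyl.
4. Order of ring formation: both benzene rings come from 1 and 14; five-membered O-ring (transient), then six-membered pyran ring (step 5); furan ring (step 13); desilylation last.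

Key step: step 5

Remark on the chemistry: the target has no stereocentre and no stereogenic double bond, so it is achiral and no configuration has to be set. The transient stereocentres in 7 and 18 are racemic and are erased. Chroman atoms are numbered O1–C8a; benzofuran atoms carry primes.

**Route**

Step 1
Reactants: 1 3,5-dimethoxybenzonitrile
Product: 2 2-iodo-3,5-dimethoxybenzonitrile
Conditions: NIS (1.05 equiv), TFA (cat.), MeCN, rt
Reagents that add atoms: N-iodosuccinimide, O=C1CCC(=O)N1I
Why: Electrophilic aromatic iodination should occur at C2, which is ortho/para to both methoxy groups and less hindered than C4 between them, as in the halogenation of other 3,5-dimethoxyaryl nitriles, aldehydes and esters.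

Step 2
Reactants: 2 2-iodo-3,5-dimethoxybenzonitrile
Product: 3 3,5-dihydroxy-2-iodobenzonitrile
Conditions: BBr3 (3 equiv), CH2Cl2, −78 °C to rt; then H2O
Reagents that add atoms: none
Why: Lewis-acid cleavage of aryl methyl ethers by BBr3 should free both phenols while the nitrile and the aryl iodide stay intact.

Step 3
Reactants: 3 3,5-dihydroxy-2-iodobenzonitrile
Product: 4 2-iodo-3,5-bis[(2-methylbut-3-yn-2-yl)oxy]benzonitrile
Conditions: 3-chloro-3-methylbut-1-yne (2.6 equiv), DBU (2.8 equiv), CuCl2·2H2O (1 mol%), MeCN, 0 °C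
Reagents that add atoms: 3-chloro-3-methylbut-1-yne, CC(C)(Cl)C#C
Why: Copper-catalysed O-alkylation of phenols with a tertiary propargylic chloride (Godfrey-type etherification) is expected to form both hindered tertiary aryl ethers, acidic phenols being good substrates.

Step 4
Reactants: 4 2-iodo-3,5-bis[(2-methylbut-3-yn-2-yl)oxy]benzonitrile
Product: 5 2-iodo-3,5-bis[(2-methylbut-3-en-2-yl)oxy]benzonitrile
Conditions: H2 (1 atm), Lindlar catalyst, quinoline, EtOAc, rt, stopped after 2 equiv H2
Reagents that add atoms: none
Why: Lindlar semihydrogenation should stop at the terminal alkenes, and quinoline poisoning plus control of hydrogen uptake should spare the C–I bond and the nitrile.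

Step 5
Reactants: 5 2-iodo-3,5-bis[(2-methylbut-3-en-2-yl)oxy]benzonitrile
Product: 9 2,2-dimethyl-7-[(2-methylbut-3-en-2-yl)oxy]chromane-5-carbonitrile, via aryl radical 6 (not isolated), via dihydrobenzofuranylmethyl radical 7 (not isolated), via chroman-3-yl radical 8 (not isolated)
Conditions: Bu3SnH (1.2 equiv) and AIBN (0.2 equiv) added by syringe pump over 8 h, PhH (0.005 M), 80 °C
Reagents that add atoms: none
Why: Bu3Sn• abstracts the iodine that marks C4a to give aryl radical 6, which closes the five-membered 2,2-dimethyl-2,3-dihydrobenzofuran ring by 5-exo-trig attack on the internal alkene carbon (new C4a–C3 bond) and leaves the future C4 as an exocyclic CH2• in primary radical 7. Radical 7 attacks the ipso carbon C4a in a 3-exo mode and the bridged spiro[2.5]octadienyl species reopens by cleavage of the C3–C4a bond (1,2-aryl or neophyl shift), so that C4 is inserted between C3 and C4a and the five-membered ring becomes the six-membered pyran ring of secondary radical 8, which takes hydrogen from Bu3SnH to give 9. The closest known reaction type is the aryl radical cyclisation with consecutive neophyl rearrangement, which turns 5-exo radicals into formal 6-endo products at low stannane concentration. No stereocentre remains in 9, the C3 stereocentre of 7 being transient and racemic. The step needs site selectivity between the two identical ethers, secured because only the ether ortho to the iodine can be reached by the aryl radical, and it needs the shift to outrun hydrogen transfer to 7, secured by slow stannane addition, by the primary-to-secondary radical gain and by stabilisation of the bridged cyclohexadienyl radical through the para oxygen and the ortho nitrile. Any direct attack of 6 on the terminal alkene carbon would lead to the same radical 8.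

Step 6
Reactants: 9 2,2-dimethyl-7-[(2-methylbut-3-en-2-yl)oxy]chromane-5-carbonitrile
Product: 11 2,2-dimethyl-7-[(2-methylbut-3-en-2-yl)oxy]chromane-5-carbaldehyde, via N-aluminio aldimine 10 (not isolated)
Conditions: DIBAL-H (1.2 equiv), CH2Cl2, −78 °C; then 1 M HCl, 0 °C, brief
Reagents that add atoms: water, O
Why: Partial reduction of the nitrile by DIBAL-H stops at the N-aluminio aldimine, which cold dilute acid hydrolyses to the aldehyde without ionising the tertiary allyl ether.

Step 7
Reactants: 11 2,2-dimethyl-7-[(2-methylbut-3-en-2-yl)oxy]chromane-5-carbaldehyde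
Product: 12 5-ethynyl-2,2-dimethyl-7-[(2-methylbut-3-en-2-yl)oxy]chromane
Conditions: Ohira–Bestmann reagent (1.3 equiv), K2CO3 (2 equiv), MeOH, 0 °C to rt
Reagents that add atoms: dimethyl (1-diazo-2-oxopropyl)phosphonate, COP(=O)(OC)C(=[N+]=[N-])C(C)=O
Why: Seyferth–Gilbert homologation in the Ohira–Bestmann variant (diazomethylphosphonate formed in situ, olefination, loss of N2 and 1,2-hydrogen shift of the alkylidene carbene) should convert the aldehyde to the terminal alkyne under mild base.

Step 8
Reactants: 12 5-ethynyl-2,2-dimethyl-7-[(2-methylbut-3-en-2-yl)oxy]chromane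
Product: 13 5-ethynyl-2,2-dimethylchroman-7-ol
Conditions: Pd(PPh3)4 (3 mol%), morpholine (3 equiv), THF, rt
Reagents that add atoms: none
Why: Tsuji–Trost deallylation, in which Pd(0) ionises only the tertiary allylic aryl ether to a π-allyl complex that morpholine captures, should free the C7 phenol while the non-allylic chroman ether cannot ionise.

Step 9
Reactants: 14 phloroglucinol
Product: 15 3,5-bis[(tert-butyldimethylsilyl)oxy]phenol
Conditions: TBSCl (2.05 equiv), imidazole (4 equiv), DMF, 0 °C to rt; chromatography
Reagents that add atoms: tert-butyldimethylsilyl chloride, CC(C)(C)[Si](C)(C)Cl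
Why: Statistical silylation of the three equivalent hydroxyls should give the bis-ether as the main fraction, separable from mono- and tris-silylated material that can be recycled.

Step 10
Reactants: 15 3,5-bis[(tert-butyldimethylsilyl)oxy]phenol
Product: 16 3,5-bis[(tert-butyldimethylsilyl)oxy]-2-iodophenol
Conditions: NIS (1.0 equiv), CH2Cl2, −40 °C
Reagents that add atoms: N-iodosuccinimide, O=C1CCC(=O)N1I
Why: Electrophilic aromatic iodination is expected ortho to the free hydroxyl because the only other position, para to it, is shielded by two flanking silyloxy groups.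

Step 11
Reactants: 16 3,5-bis[(tert-butyldimethylsilyl)oxy]-2-iodophenol
Product: 17 2-iodo-3,5-bis[(tert-butyldimethylsilyl)oxy]phenyl 3-methylbut-2-en-1-yl ether
Conditions: 3-methylbut-2-en-1-ol (1.3 equiv), PPh3, DIAD, THF, 0 °C to rt
Reagents that add atoms: 3-methylbut-2-en-1-ol, CC(C)=CCO
Why: Mitsunobu etherification at the primary allylic carbon proceeds under neutral conditions that leave the aryl silyl ethers untouched.

Step 12
Reactants: 17 2-iodo-3,5-bis[(tert-butyldimethylsilyl)oxy]phenyl 3-methylbut-2-en-1-yl ether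
Product: 19 2-iodo-6-(2-methylbut-3-en-2-yl)-3,5-bis[(tert-butyldimethylsilyl)oxy]phenol, via ortho-dienone 18 (not isolated)
Conditions: PhNEt2, 185 °C (sealed tube, microwave), 1 h
Reagents that add atoms: none
Why: The aromatic Claisen rearrangement ([3,3]) delivers the allyl terminus to the only ortho carbon that bears hydrogen, which creates the quaternary carbon of the 1,1-dimethylallyl group, and tautomerisation of dienone 18 makes the shift irreversible while iodine blocks the other ortho carbon.

Step 13
Reactants: 13 5-ethynyl-2,2-dimethylchroman-7-ol; 19 2-iodo-6-(2-methylbut-3-en-2-yl)-3,5-bis[(tert-butyldimethylsilyl)oxy]phenol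
Product: 21 5-[4,6-bis[(tert-butyldimethylsilyl)oxy]-7-(2-methylbut-3-en-2-yl)benzofuran-2-yl]-2,2-dimethylchroman-7-ol, via 2-alkynylphenol 20 (not isolated)
Conditions: PdCl2(PPh3)2 (5 mol%), CuI (10 mol%), Et3N–DMF (1:2), 60 °C, Ar
Reagents that add atoms: none
Why: Sonogashira coupling followed in the same flask by 5-endo-dig closure of the ortho-alkynylphenol (Castro/Larock-type benzofuran annulation) should give the 2-arylbenzofuran, and only the free hydroxyl next to the 1,1-dimethylallyl group can close because the other ortho oxygen is silylated.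

Step 14
Reactants: 21 5-[4,6-bis[(tert-butyldimethylsilyl)oxy]-7-(2-methylbut-3-en-2-yl)benzofuran-2-yl]-2,2-dimethylchroman-7-ol
Product: 22 2-(7-hydroxy-2,2-dimethylchroman-5-yl)-7-(2-methylbut-3-en-2-yl)benzofuran-4,6-diol (CNP0300714.0)
Conditions: TBAF (2.2 equiv), AcOH (2.2 equiv), THF, 0 °C, Ar
Reagents that add atoms: none
Why: Fluoride cleavage of the aryl silyl ethers under acetic acid buffering avoids both strong acid, which could cyclise the ortho-(1,1-dimethylallyl)phenol onto its vinyl group, and free phenoxides that are sensitive to air.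

**Compound list**

1 | 3,5-dimethoxybenzonitrile | N#Cc1cc(OC)cc(OC)c1 | starting material
2 | 2-iodo-3,5-dimethoxybenzonitrile | N#Cc1cc(OC)cc(OC)c1I | intermediate
3 | 3,5-dihydroxy-2-iodobenzonitrile | N#Cc1cc(O)cc(O)c1I | intermediate
4 | 2-iodo-3,5-bis[(2-methylbut-3-yn-2-yl)oxy]benzonitrile | N#Cc1cc(OC(C)(C)C#C)cc(OC(C)(C)C#C)c1I | intermediate
5 | 2-iodo-3,5-bis[(2-methylbut-3-en-2-yl)oxy]benzonitrile | N#Cc1cc(OC(C)(C)C=C)cc(OC(C)(C)C=C)c1I | intermediate
6 | 2-cyano-4,6-bis[(2-methylbut-3-en-2-yl)oxy]phenyl radical | N#Cc1cc(OC(C)(C)C=C)cc(OC(C)(C)C=C)[c]1 | intermediate (not isolated)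
7 | {4-cyano-2,2-dimethyl-6-[(2-methylbut-3-en-2-yl)oxy]-2,3-dihydrobenzofuran-3-yl}methyl radical (racemic) | N#Cc1cc(OC(C)(C)C=C)cc2OC(C)(C)C([CH2])c12 | intermediate (not isolated)
8 | 5-cyano-2,2-dimethyl-7-[(2-methylbut-3-en-2-yl)oxy]chroman-3-yl radical | N#Cc1cc(OC(C)(C)C=C)cc2OC(C)(C)[CH]Cc12 | intermediate (not isolated)
9 | 2,2-dimethyl-7-[(2-methylbut-3-en-2-yl)oxy]chromane-5-carbonitrile | N#Cc1cc(OC(C)(C)C=C)cc2OC(C)(C)CCc12 | intermediate
10 | N-(diisobutylaluminio) aldimine of 11 | CC(C)C[Al](CC(C)C)N=Cc1cc(OC(C)(C)C=C)cc2OC(C)(C)CCc12 | intermediate (not isolated)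
11 | 2,2-dimethyl-7-[(2-methylbut-3-en-2-yl)oxy]chromane-5-carbaldehyde | O=Cc1cc(OC(C)(C)C=C)cc2OC(C)(C)CCc12 | intermediate
12 | 5-ethynyl-2,2-dimethyl-7-[(2-methylbut-3-en-2-yl)oxy]chromane | C#Cc1cc(OC(C)(C)C=C)cc2OC(C)(C)CCc12 | intermediate
13 | 5-ethynyl-2,2-dimethylchroman-7-ol | C#Cc1cc(O)cc2OC(C)(C)CCc12 | intermediate
14 | phloroglucinol (benzene-1,3,5-triol) | Oc1cc(O)cc(O)c1 | starting material
15 | 3,5-bis[(tert-butyldimethylsilyl)oxy]phenol | Oc1cc(O[Si](C)(C)C(C)(C)C)cc(O[Si](C)(C)C(C)(C)C)c1 | intermediate
16 | 3,5-bis[(tert-butyldimethylsilyl)oxy]-2-iodophenol | Oc1c(I)c(O[Si](C)(C)C(C)(C)C)cc(O[Si](C)(C)C(C)(C)C)c1 | intermediate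
17 | 2-iodo-3,5-bis[(tert-butyldimethylsilyl)oxy]phenyl 3-methylbut-2-en-1-yl ether | CC(C)=CCOc1c(I)c(O[Si](C)(C)C(C)(C)C)cc(O[Si](C)(C)C(C)(C)C)c1 | intermediate
18 | 2-iodo-6-(2-methylbut-3-en-2-yl)-3,5-bis[(tert-butyldimethylsilyl)oxy]cyclohexa-2,4-dien-1-one (racemic) | O=C1C(I)=C(O[Si](C)(C)C(C)(C)C)C=C(O[Si](C)(C)C(C)(C)C)C1C(C)(C)C=C | intermediate (not isolated)
19 | 2-iodo-6-(2-methylbut-3-en-2-yl)-3,5-bis[(tert-butyldimethylsilyl)oxy]phenol | Oc1c(I)c(O[Si](C)(C)C(C)(C)C)cc(O[Si](C)(C)C(C)(C)C)c1C(C)(C)C=C | intermediate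
20 | 2-[(7-hydroxy-2,2-dimethylchroman-5-yl)ethynyl]-6-(2-methylbut-3-en-2-yl)-3,5-bis[(tert-butyldimethylsilyl)oxy]phenol | Oc1c(C#Cc2cc(O)cc3OC(C)(C)CCc23)c(O[Si](C)(C)C(C)(C)C)cc(O[Si](C)(C)C(C)(C)C)c1C(C)(C)C=C | intermediate (not isolated)
21 | 5-[4,6-bis[(tert-butyldimethylsilyl)oxy]-7-(2-methylbut-3-en-2-yl)benzofuran-2-yl]-2,2-dimethylchroman-7-ol | C=CC(C)(C)c1c(O[Si](C)(C)C(C)(C)C)cc(O[Si](C)(C)C(C)(C)C)c2cc(-c3cc(O)cc4c3CCC(C)(C)O4)oc12 | intermediate
22 | 2-(7-hydroxy-2,2-dimethylchroman-5-yl)-7-(2-methylbut-3-en-2-yl)benzofuran-4,6-diol | C=CC(C)(C)c1c(O)cc(O)c2cc(-c3cc(O)cc4c3CCC(C)(C)O4)oc12 | target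

**Step count and risks**

Total step count: 14 (steps 1–8 northern fragment, steps 9–12 southern fragment, steps 13–14 union and deprotection).
Longest linear sequence: 10 steps (steps 1–8, 13, 14).

Steps most likely to fail:

Step 5. Hydrogen transfer to the five-ring radical 7 before the 1,2-aryl shift would leave an unexpanded 3-methyl-dihydrobenzofuran, and the ring-expanded radical 8 could fragment at the O1–C2 bond. The fallback separates ring closure from ring expansion and runs the expansion with no hydrogen donor present. It sets out from 5 and returns at 9. Aryl iodide 5 is cyclised with Bu3SnH in the presence of excess TEMPO (benzene, 70 °C), which traps the 5-exo radical as the isolated five-membered-ring alkoxyamine 1-{[4-cyano-2,2-dimethyl-6-[(2-methylbut-3-en-2-yl)oxy]-2,3-dihydrobenzofuran-3-yl]methoxy}-2,2,6,6-tetramethylpiperidine F1. Zn in AcOH–THF–H2O at rt cleaves the N–O bond to the primary alcohol 3-(hydroxymethyl)-2,2-dimethyl-6-[(2-methylbut-3-en-2-yl)oxy]-2,3-dihydrobenzofuran-4-carbonitrile F2. I2, PPh3 and imidazole convert it to the primary iodide 3-(iodomethyl)-2,2-dimethyl-6-[(2-methylbut-3-en-2-yl)oxy]-2,3-dihydrobenzofuran-4-carbonitrile F3. Iodine-atom-transfer isomerisation (hexabutylditin 10 mol%, sunlamp, benzene, 80 °C) then lets the primary radical live until the neophyl shift has occurred and caps the expanded radical with iodine, which should give 3-iodo-2,2-dimethyl-7-[(2-methylbut-3-en-2-yl)oxy]chromane-5-carbonitrile F4. Ordinary Bu3SnH/AIBN reduction of F4 gives 9.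

Step 12. The [3,3] shift may go to the iodine-bearing ortho carbon and be followed by a Cope shift to the para carbon (normal-prenyl isomer), and iodine may be lost at 185 °C. The fallback performs the Claisen shift before iodine is present, on a symmetric ether whose two ortho carbons are equivalent. It sets out from 15 and returns at 19. Mitsunobu etherification of 15 with 3-methylbut-2-en-1-ol gives 3,5-bis[(tert-butyldimethylsilyl)oxy]phenyl 3-methylbut-2-en-1-yl ether F5. Heating in PhNEt2 (185 °C) gives 2-(2-methylbut-3-en-2-yl)-3,5-bis[(tert-butyldimethylsilyl)oxy]phenol F6. Iodination with NIS at −78 °C in CH2Cl2 then gives 19; ring iodination of the trioxygenated arene is expected to be much faster than iodoetherification of the hindered vinyl group, and the position para to the hydroxyl is shielded by two silyloxy groups.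

Step 13. Oxidative addition into the electron-rich, doubly ortho-substituted C–I bond may be slow, so that copper-mediated homocoupling of alkyne 13 and incomplete ring closure compete. The fallback separates C–C coupling from C–O ring closure and changes the closure to π-acid catalysis. It sets out from 13 and 19 and returns at 21. A copper-free Sonogashira coupling (XPhos-Pd precatalyst, Cs2CO3, MeCN, 40 °C, slow addition of 13) is stopped at the 2-alkynylphenol 20, which is isolated. Gold(I)-catalysed 5-endo-dig hydroalkoxylation (Ph3PAuNTf2, 2 mol%, CH2Cl2, rt) then closes the furan ring to 21 under neutral conditions that keep both silyl ethers in place.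

**Further compounds**

F1 | step 5 | 1-{[4-cyano-2,2-dimethyl-6-[(2-methylbut-3-en-2-yl)oxy]-2,3-dihydrobenzofuran-3-yl]methoxy}-2,2,6,6-tetramethylpiperidine (racemic) | N#Cc1cc(OC(C)(C)C=C)cc2OC(C)(C)C(CON3C(C)(C)CCCC3(C)C)c12
F2 | step 5 | 3-(hydroxymethyl)-2,2-dimethyl-6-[(2-methylbut-3-en-2-yl)oxy]-2,3-dihydrobenzofuran-4-carbonitrile (racemic) | N#Cc1cc(OC(C)(C)C=C)cc2OC(C)(C)C(CO)c12
F3 | step 5 | 3-(iodomethyl)-2,2-dimethyl-6-[(2-methylbut-3-en-2-yl)oxy]-2,3-dihydrobenzofuran-4-carbonitrile (racemic) | N#Cc1cc(OC(C)(C)C=C)cc2OC(C)(C)C(CI)c12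
F4 | step 5 | 3-iodo-2,2-dimethyl-7-[(2-methylbut-3-en-2-yl)oxy]chromane-5-carbonitrile (racemic) | N#Cc1cc(OC(C)(C)C=C)cc2OC(C)(C)C(I)Cc12
F5 | step 12 | 3,5-bis[(tert-butyldimethylsilyl)oxy]phenyl 3-methylbut-2-en-1-yl ether | CC(C)=CCOc1cc(O[Si](C)(C)C(C)(C)C)cc(O[Si](C)(C)C(C)(C)C)c1
F6 | step 12 | 2-(2-methylbut-3-en-2-yl)-3,5-bis[(tert-butyldimethylsilyl)oxy]phenol | Oc1cc(O[Si](C)(C)C(C)(C)C)cc(O[Si](C)(C)C(C)(C)C)c1C(C)(C)C=C
F0 | step 13 | none | none
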